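Ring B is closed last, by making the C6–C7 bond (labdane numbering) in an intramolecular Hosomi–Sakurai conjugate addition. The step exploits the 1,3-relation in ring B between C6 and the exocyclic C8=C17 methylene: C17=C8–C7–C6 is the retron of an allylsilane attacking an acceptor carbon. In one operation it should form C6–C7, close ring B, create the 8(17)-alkene and leave a C4 ketone through which C5 (epimerisation) and the C4 quaternary centre (homologation, methylation) are then set. The precursor is a monocyclic seco-B compound: ring A as a 2-methylenecyclohexanone whose quaternary C10 carries C9 with a 2-(trimethylsilylmethyl)allyl unit and the side chain, assembled by an Ireland–Claisen rearrangement.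

Key step: step 12

Remark: locants C1–C20 are labdane locants (ring A = C1–C5 and C10; ring B = C5–C10); the target is read as an ent-labdane with the acyloxymethyl carbon C19 axial on C4 (cis to the C10 methyl), 13R, esterified with (R)-2-methylbutanoic acid, which is assumed to be purchasable.

Step 1
Reactants: 1 (R)-citronellol
Product: 2 (R)-citronellyl tert-butyldiphenylsilyl ether
Conditions: t-BuPh2SiCl, imidazole, CH2Cl2, 0 °C → rt
Reagents that add atoms: tert-butyl(chloro)diphenylsilane (CC(C)(C)[Si](Cl)(c1ccccc1)c1ccccc1)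
Why: Silyl ether formation masks the future C15 oxygen with a group that should survive the bases, organometallics, Lewis acid and aqueous acid used later and is removed by fluoride at the end.

Step 2
Reactants: 2 (R)-citronellyl tert-butyldiphenylsilyl ether
Product: 4 (4R)-6-(tert-butyldiphenylsilyloxy)-4-methylhexan-1-ol, via aldehyde 3 (not isolated)
Conditions: O3, CH2Cl2/MeOH, −78 °C; then NaBH4, −78 °C → rt
Reagents that add atoms: ozone ([O-][O+]=O)
Why: Ozonolysis of the trisubstituted alkene with borohydride work-up should give the primary alcohol (future C9) directly, leaving the C13 stereocentre untouched.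

Step 3
Reactants: 4 (4R)-6-(tert-butyldiphenylsilyloxy)-4-methylhexan-1-ol
Product: 5 (3R)-6-bromo-3-methylhexyl tert-butyldiphenylsilyl ether
Conditions: CBr4, PPh3, CH2Cl2, 0 °C
Reagents that add atoms: tetrabromomethane (BrC(Br)(Br)Br)
Why: The Appel reaction converts the unhindered primary alcohol into the bromide under neutral conditions that keep the silyl ether.

Step 4
Reactants: 5 (3R)-6-bromo-3-methylhexyl tert-butyldiphenylsilyl ether
Product: 6 (5R)-7-(tert-butyldiphenylsilyloxy)-5-methylheptanoic acid
Conditions: Mg, THF, reflux; CO2, −78 °C → rt; aq. HCl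
Reagents that add atoms: carbon dioxide (O=C=O)
Why: Grignard formation and carboxylation add the single carbon that becomes C8 and deliver the acid needed for the ester enolate Claisen step.

Step 5
Reactants: 7 3-methylcyclohex-2-en-1-one
Product: 8 2-iodo-3-methylcyclohex-2-en-1-one
Conditions: I2, pyridine, CH2Cl2, rt
Reagents that add atoms: iodine (II)
Why: Pyridine-mediated α-iodination of the enone (conjugate addition of pyridine, iodination of the enolate, elimination) installs the vinyl iodide that later carries C6.

Step 6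
Reactants: 8 2-iodo-3-methylcyclohex-2-en-1-one
Product: 9 (1R)-2-iodo-3-methylcyclohex-2-en-1-ol
Conditions: (S)-2-methyl-CBS-oxazaborolidine (C18H20BNO, 20 mol%), BH3·SMe2, THF, −20 °C
Reagents that add atoms: none
Why: Corey–Bakshi–Shibata reduction with the iodoalkenyl carbon as the large group should give the (R)-allylic alcohol, the carbinol centre (future C4) that later steers the Claisen step and is then erased.

Step 7
Reactants: 9 (1R)-2-iodo-3-methylcyclohex-2-en-1-ol
Product: 10 (1R)-2-(hydroxymethyl)-3-methylcyclohex-2-en-1-ol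
Conditions: Bu3SnCH2OH, Pd(PPh3)4 (5 mol%), dioxane, 90 °C
Reagents that add atoms: (tributylstannyl)methanol (CCCC[Sn](CCCC)(CCCC)CO)
Why: Stille coupling of the vinyl iodide (zerovalent palladium) with the hydroxymethyl stannane introduces C6 as a primary allylic alcohol without touching the carbinol centre.

Step 8
Reactants: 10 (1R)-2-(hydroxymethyl)-3-methylcyclohex-2-en-1-ol; 6 (5R)-7-(tert-butyldiphenylsilyloxy)-5-methylheptanoic acid
Product: 11 [(6R)-6-hydroxy-2-methylcyclohex-1-en-1-yl]methyl (5R)-7-(tert-butyldiphenylsilyloxy)-5-methylheptanoate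
Conditions: EDC·HCl, DMAP (cat.), CH2Cl2, −20 → 0 °C
Reagents that add atoms: none
Why: Steglich-type carbodiimide esterification should acylate the primary allylic hydroxyl (C6–OH) much faster than the hindered secondary one.

Step 9
Reactants: 11 [(6R)-6-hydroxy-2-methylcyclohex-1-en-1-yl]methyl (5R)-7-(tert-butyldiphenylsilyloxy)-5-methylheptanoate
Product: 14 methyl (2S,5R)-7-(tert-butyldiphenylsilyloxy)-2-[(1S,3R)-3-hydroxy-1-methyl-2-methylidenecyclohexyl]-5-methylheptanoate, via bis-silyl ketene acetal 12 (not isolated), via carboxylic acid 13 (not isolated)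
Conditions: LiN(i-Pr)2 (2.3 equiv), THF/DMPU, −78 °C; Me3SiCl; −78 → 65 °C; 1 M HCl; then Me3SiCHN2, PhMe/MeOH, 0 °C
Reagents that add atoms: (trimethylsilyl)diazomethane (C[Si](C)(C)C=[N+]=[N-])
Why: Ireland–Claisen rearrangement: enolisation in THF/DMPU should give the Z silyl ketene acetal, the chair transition state then relates C9 to the new quaternary C10 as in the target, and bond formation at C10 anti to the C4 silyloxy group (held pseudoaxial by A(1,2) strain with the C5 substituent) transfers the absolute configuration from C4; esterification of the crude acid gives the methyl ester.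

Step 10
Reactants: 14 methyl (2S,5R)-7-(tert-butyldiphenylsilyloxy)-2-[(1S,3R)-3-hydroxy-1-methyl-2-methylidenecyclohexyl]-5-methylheptanoate
Product: 16 seco-B allylsilane alcohol (C8 as 2-substituted allyltrimethylsilane; C4–OH; C5=C6 methylidene), via tertiary carbinol 15 (not isolated)
Conditions: Me3SiCH2MgCl, CeCl3, THF, −78 °C → rt; then SiO2, CH2Cl2, rt
Reagents that add atoms: (trimethylsilyl)methylmagnesium chloride (C[Si](C)(C)C[Mg]Cl)
Why: Cerium-mediated double addition of the silylmethyl Grignard reagent to the ester, then Peterson elimination on silica, should turn the C8 ester regiospecifically into the allylsilane (C7 and C17 introduced).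

Step 11
Reactants: 16 seco-B allylsilane alcohol
Product: 17 seco-B enone (C4 ketone conjugated to the C5=C6 exocyclic methylene; allylsilane on C9)
Conditions: MnO2, CH2Cl2, rt
Reagents that add atoms: none
Why: MnO2 oxidises the allylic alcohol under neutral conditions to the α-methylene ketone, removes the now spent C4 stereocentre and leaves the allylsilane untouched.

Step 12
Reactants: 17 seco-B enone
Product: 19 trans-fused 8(17)-methylidene decalin-4-one (18,19-dinor core carrying the silyl-protected side chain), via aluminium enolate 18 (not isolated)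
Conditions: EtAlCl2, PhMe, −78 → −20 °C; aq. NaHCO3; then NaOMe (cat.), MeOH, rt
Reagents that add atoms: none
Why: Intramolecular Hosomi–Sakurai conjugate addition: EtAlCl2 binds the C4 carbonyl of the s-cis exocyclic enone, the allylsilane γ-carbon C7 adds to the enone terminus C6, the β-silyl cation at C8 loses the silyl group to leave the C8=C17 exocyclic methylene, and the aluminium enolate 18 is protonated at C5 on work-up. The closest known reaction type is the Lewis acid-promoted intramolecular addition of 2-substituted allylsilanes to enones, which gives methylenecyclohexanes. Ring B closes through a chair-like six-membered transition state, 6-endo-trig at the enone terminus, with the C9 side chain equatorial. The only new stereocentre is C5, which is α to the C4 ketone and is therefore equilibrated with NaOMe to the trans ring fusion (H-5 anti to the C10 methyl group), while C9 and C10 come from step 9. The step needs 1,4- rather than 1,2-addition to the ketone and C–C bond formation before protodesilylation; the strained bridged product of 1,2-attack, the aluminium Lewis acid and the low temperature should secure this.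

Step 13
Reactants: 19 trans-fused 8(17)-methylidene decalin-4-one
Product: 21 C4 formyl compound (C19 aldehyde; mixture of C4 epimers), via enol ether 20 (not isolated)
Conditions: MeOCH2PPh3Cl, KN(SiMe3)2, THF, 0 °C → rt; then 2 M HCl, THF, rt
Reagents that add atoms: (methoxymethyl)triphenylphosphonium chloride (COC[P+](c1ccccc1)(c1ccccc1)c1ccccc1.[Cl-]); water (O)
Why: Wittig methoxymethylenation of the C4 ketone and mild acid hydrolysis of the enol ether give the homologous aldehyde, whose C4 configuration is irrelevant because it is enolised in the next step.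

Step 14
Reactants: 21 C4 formyl compound
Product: 22 quaternary aldehyde (C4 bearing equatorial C18 methyl and axial C19 formyl)
Conditions: KOt-Bu, MeI, THF/t-BuOH, 0 °C → rt
Reagents that add atoms: iodomethane (CI)
Why: C-methylation of the aldehyde enolate from the face opposite the axial C10 methyl group (1,3-diaxial shielding) should place the new methyl equatorial and the formyl group axial, cis to the C10 methyl.

Step 15
Reactants: 22 quaternary aldehyde
Product: 23 C19 primary alcohol
Conditions: NaBH4, MeOH, 0 °C
Reagents that add atoms: none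
Why: Borohydride reduction of the non-enolisable neopentyl aldehyde gives the axial hydroxymethyl group.

Step 16
Reactants: 23 C19 primary alcohol; 24 (R)-2-methylbutanoic acid
Product: 25 C19 (R)-2-methylbutanoate with C15 silyl ether
Conditions: EDC·HCl, DMAP, CH2Cl2, rt → 40 °C
Reagents that add atoms: none
Why: Steglich esterification acylates the hindered primary alcohol, and no base strong enough to epimerise the α-centre of the acid is present.

Step 17
Reactants: 25 C19 (R)-2-methylbutanoate with C15 silyl ether
Product: 26 C15 primary alcohol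
Conditions: Bu4NF, AcOH, THF, rt
Reagents that add atoms: none
Why: Fluoride-mediated desilylation buffered with acetic acid frees the C15 hydroxyl without cleaving or epimerising the hindered ester.

Step 18
Reactants: 26 C15 primary alcohol
Product: 27 target acid CNP0365997.1
Conditions: TEMPO (cat.), PhI(OAc)2, MeCN/H2O, rt
Reagents that add atoms: water (O)
Why: The nitroxyl-catalysed oxidation takes the primary alcohol through the aldehyde hydrate to the carboxylic acid and should leave the 1,1-disubstituted alkene and the ester untouched.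

Compound list
1 | (R)-citronellol, (3R)-3,7-dimethyloct-6-en-1-ol | CC(C)=CCC[C@@H](C)CCO | starting material
2 | tert-butyl{[(3R)-3,7-dimethyloct-6-en-1-yl]oxy}diphenylsilane | CC(C)=CCC[C@@H](C)CCO[Si](c1ccccc1)(c1ccccc1)C(C)(C)C | intermediate
3 | (4R)-6-[(tert-butyldiphenylsilyl)oxy]-4-methylhexanal | O=CCC[C@@H](C)CCO[Si](c1ccccc1)(c1ccccc1)C(C)(C)C | intermediate
4 | (4R)-6-[(tert-butyldiphenylsilyl)oxy]-4-methylhexan-1-ol | OCCC[C@@H](C)CCO[Si](c1ccccc1)(c1ccccc1)C(C)(C)C | intermediate
5 | {[(3R)-6-bromo-3-methylhexyl]oxy}(tert-butyl)diphenylsilane | BrCCC[C@@H](C)CCO[Si](c1ccccc1)(c1ccccc1)C(C)(C)C | intermediate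
6 | (5R)-7-[(tert-butyldiphenylsilyl)oxy]-5-methylheptanoic acid | OC(=O)CCC[C@@H](C)CCO[Si](c1ccccc1)(c1ccccc1)C(C)(C)C | intermediate
7 | 3-methylcyclohex-2-en-1-one | CC1=CC(=O)CCC1 | starting material
8 | 2-iodo-3-methylcyclohex-2-en-1-one | CC1=C(I)C(=O)CCC1 | intermediate
9 | (1R)-2-iodo-3-methylcyclohex-2-en-1-ol | CC1=C(I)[C@H](O)CCC1 | intermediate
10 | (1R)-2-(hydroxymethyl)-3-methylcyclohex-2-en-1-ol | CC1=C(CO)[C@H](O)CCC1 | intermediate
11 | [(6R)-6-hydroxy-2-methylcyclohex-1-en-1-yl]methyl (5R)-7-[(tert-butyldiphenylsilyl)oxy]-5-methylheptanoate | CC1=C(COC(=O)CCC[C@@H](C)CCO[Si](c2ccccc2)(c2ccccc2)C(C)(C)C)[C@H](O)CCC1 | intermediate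
12 | (Z)-trimethylsilyl ketene acetal of 11 with the ring hydroxyl as its trimethylsilyl ether | CC1=C(CO/C(O[Si](C)(C)C)=C/CC[C@@H](C)CCO[Si](c2ccccc2)(c2ccccc2)C(C)(C)C)[C@H](O[Si](C)(C)C)CCC1 | intermediate
13 | (2S,5R)-7-[(tert-butyldiphenylsilyl)oxy]-2-[(1S,3R)-3-hydroxy-1-methyl-2-methylidenecyclohexyl]-5-methylheptanoic acid (labdane locants 4R,9S,10S,13R; C4–OH trans to C9 on ring A) | C=C1[C@H](O)CCC[C@@]1(C)[C@H](CC[C@@H](C)CCO[Si](c2ccccc2)(c2ccccc2)C(C)(C)C)C(=O)O | intermediate
14 | methyl (2S,5R)-7-[(tert-butyldiphenylsilyl)oxy]-2-[(1S,3R)-3-hydroxy-1-methyl-2-methylidenecyclohexyl]-5-methylheptanoate | C=C1[C@H](O)CCC[C@@]1(C)[C@H](CC[C@@H](C)CCO[Si](c2ccccc2)(c2ccccc2)C(C)(C)C)C(=O)OC | intermediate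
15 | tertiary carbinol from 14: C8 bearing OH and two trimethylsilylmethyl groups (labdane locants 4R,9S,10S,13R) | C=C1[C@H](O)CCC[C@@]1(C)[C@H](CC[C@@H](C)CCO[Si](c2ccccc2)(c2ccccc2)C(C)(C)C)C(O)(C[Si](C)(C)C)C[Si](C)(C)C | intermediate
16 | (1R,3S)-3-[(3S,6R)-8-[(tert-butyldiphenylsilyl)oxy]-6-methyl-2-methylidene-1-(trimethylsilyl)octan-3-yl]-3-methyl-2-methylidenecyclohexan-1-ol | C=C1[C@H](O)CCC[C@@]1(C)[C@H](CC[C@@H](C)CCO[Si](c2ccccc2)(c2ccccc2)C(C)(C)C)C(=C)C[Si](C)(C)C | intermediate
17 | (3S)-3-[(3S,6R)-8-[(tert-butyldiphenylsilyl)oxy]-6-methyl-2-methylidene-1-(trimethylsilyl)octan-3-yl]-3-methyl-2-methylidenecyclohexan-1-one | C=C1C(=O)CCC[C@@]1(C)[C@H](CC[C@@H](C)CCO[Si](c2ccccc2)(c2ccccc2)C(C)(C)C)C(=C)C[Si](C)(C)C | intermediate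
18 | chloro(ethyl)aluminium enolate of 19 (C4=C5 enolate; labdane locants 9R,10S,13R) | C=C1CCC2=C(O[Al](Cl)CC)CCC[C@@]2(C)[C@@H]1CC[C@@H](C)CCO[Si](c3ccccc3)(c3ccccc3)C(C)(C)C | intermediate
19 | trans-fused 8(17)-methylidene decalin-4-one lacking C18 and C19, C15 as tert-butyldiphenylsilyl ether (labdane locants 5S,9R,10S,13R; H-5 anti to the C10 methyl) | C=C1CC[C@@H]2C(=O)CCC[C@@]2(C)[C@@H]1CC[C@@H](C)CCO[Si](c3ccccc3)(c3ccccc3)C(C)(C)C | intermediate
20 | C4 methoxymethylidene enol ether of 19 (E/Z mixture; labdane locants 5S,9R,10S,13R) | C=C1CC[C@@H]2C(=COC)CCC[C@@]2(C)[C@@H]1CC[C@@H](C)CCO[Si](c3ccccc3)(c3ccccc3)C(C)(C)C | intermediate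
21 | C4 formyl compound (C19 aldehyde; mixture of C4 epimers; C5, C9, C10 and C13 arranged as in 19) | C=C1CC[C@@H]2C(C=O)CCC[C@@]2(C)[C@@H]1CC[C@@H](C)CCO[Si](c3ccccc3)(c3ccccc3)C(C)(C)C | intermediate
22 | quaternary C19 aldehyde, C18 methyl equatorial (labdane locants 4R,5S,9R,10S,13R) | C=C1CC[C@@H]2[C@](C)(C=O)CCC[C@@]2(C)[C@@H]1CC[C@@H](C)CCO[Si](c3ccccc3)(c3ccccc3)C(C)(C)C | intermediate
23 | C19 primary alcohol (labdane locants 4R,5S,9R,10S,13R) | C=C1CC[C@@H]2[C@](C)(CO)CCC[C@@]2(C)[C@@H]1CC[C@@H](C)CCO[Si](c3ccccc3)(c3ccccc3)C(C)(C)C | intermediate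
24 | (2R)-2-methylbutanoic acid | CC[C@@H](C)C(=O)O | starting material
25 | C19 (2R)-2-methylbutanoate, C15 tert-butyldiphenylsilyl ether (labdane locants 4R,5S,9R,10S,13R) | C=C1CC[C@@H]2[C@](C)(COC(=O)[C@H](C)CC)CCC[C@@]2(C)[C@@H]1CC[C@@H](C)CCO[Si](c3ccccc3)(c3ccccc3)C(C)(C)C | intermediate
26 | C19 (2R)-2-methylbutanoate, C15 primary alcohol (labdane locants 4R,5S,9R,10S,13R) | C=C1CC[C@@H]2[C@](C)(COC(=O)[C@H](C)CC)CCC[C@@]2(C)[C@@H]1CC[C@@H](C)CCO | intermediate
27 | CNP0365997.1, (4R,5S,9R,10S,13R)-19-[(2R)-2-methylbutanoyloxy]-ent-labd-8(17)-en-15-oic acid (labdane locants) | C=C1CC[C@@H]2[C@](C)(COC(=O)[C@H](C)CC)CCC[C@@]2(C)[C@@H]1CC[C@@H](C)CC(=O)O | target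

Total step count: 18. Longest linear sequence: 15 steps (steps 1–4, then 8–18).

Steps most likely to fail

Step 12. The Lewis acid may cause protodesilylation of the allylsilane, or attack of C7 on the C4 carbonyl carbon, faster than conjugate addition at C6. The fallback sets out from carboxylic acid 13, which is isolated instead of being esterified, and comes back at ketone 19. Excess MeLi in THF should convert the acid into hydroxy methyl ketone F1, and Wittig methylenation with Ph3P=CH2 should give isopropenyl alcohol F2. MnO2 then gives isopropenyl enone F3. Me2AlCl in CH2Cl2 (−78 → 0 °C) closes the same C6–C7 bond by an intramolecular Lewis acid-catalysed conjugate ene reaction, in which a hydrogen of the C17 methyl group is transferred instead of a silyl group being lost. Equilibration with NaOMe as in step 12 then gives 19.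

Step 9. Acyl migration to the neighbouring alkoxide before silylation, incomplete control of the ketene acetal geometry, or bond formation on the C10 face syn to the small trimethylsilyloxy group would erode the C9/C10 configuration. The fallback sets out from ester 11 and comes back at allylsilane alcohol 16. It carries a permanent, bulkier directing group through two steps. t-BuMe2SiCl and imidazole give silyl ether F4, in which no alkoxide is present during enolisation. The Ireland–Claisen rearrangement and esterification under the conditions of step 9 give methyl ester F5. The silylmethyl Grignard/CeCl3 sequence of step 10 gives protected allylsilane F6. HF·pyridine in THF, which spares the primary tert-butyldiphenylsilyl ether, then frees the C4 hydroxyl to give 16.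

Step 10. The second addition to the hindered, α-branched ester may stall, or enolisation may return starting material. The fallback sets out from methyl ester 14 and comes back at 16. Me3SiCH2Li in THF at −78 °C adds only once, because the product is held as its enolate, and should give α-silyl ketone F7. Non-basic methylenation of the ketone with Cp2TiMe2 in toluene at 65 °C then gives the allylsilane 16 by olefination rather than by addition and elimination.

Further compounds
F1 | step 12 | hydroxy methyl ketone: C8 acetyl analogue of 14 (C4–OH, C5=C6 methylidene) | C=C1[C@H](O)CCC[C@@]1(C)[C@H](CC[C@@H](C)CCO[Si](c2ccccc2)(c2ccccc2)C(C)(C)C)C(C)=O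
F2 | step 12 | isopropenyl alcohol: C8 isopropenyl analogue of 16 | C=C1[C@H](O)CCC[C@@]1(C)[C@H](CC[C@@H](C)CCO[Si](c2ccccc2)(c2ccccc2)C(C)(C)C)C(C)=C
F3 | step 12 | isopropenyl enone: C8 isopropenyl analogue of 17 | C=C1C(=O)CCC[C@@]1(C)[C@H](CC[C@@H](C)CCO[Si](c2ccccc2)(c2ccccc2)C(C)(C)C)C(C)=C
F4 | step 9 | tert-butyldimethylsilyl ether of 11 | CC1=C(COC(=O)CCC[C@@H](C)CCO[Si](c2ccccc2)(c2ccccc2)C(C)(C)C)[C@H](O[Si](C)(C)C(C)(C)C)CCC1
F5 | step 9 | tert-butyldimethylsilyl ether of 14 | C=C1[C@H](O[Si](C)(C)C(C)(C)C)CCC[C@@]1(C)[C@H](CC[C@@H](C)CCO[Si](c2ccccc2)(c2ccccc2)C(C)(C)C)C(=O)OC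
F6 | step 9 | tert-butyldimethylsilyl ether of 16 | C=C1[C@H](O[Si](C)(C)C(C)(C)C)CCC[C@@]1(C)[C@H](CC[C@@H](C)CCO[Si](c2ccccc2)(c2ccccc2)C(C)(C)C)C(=C)C[Si](C)(C)C
F7 | step 10 | α-silyl ketone: C8 (trimethylsilyl)acetyl analogue of 14 | C=C1[C@H](O)CCC[C@@]1(C)[C@H](CC[C@@H](C)CCO[Si](c2ccccc2)(c2ccccc2)C(C)(C)C)C(=O)C[Si](C)(C)C
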